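Z.E at the asked time is whatever Z the dissolved E has captured, minus what has since moved on to Q, so I keep the books on Z in fractions of its charge.

    G ⇌ E, rate k1*(csat - [E]) (k1 = 1.04 s⁻¹, csat = 61 mM)
    Z + E → Z.E (k2 = 0.803 L mol⁻¹ s⁻¹)
    Z → J (k3 = 0.0414 s⁻¹)
    Z.E ⇌ Q (K4 = 0.80, k4 = 0.0119 s⁻¹)

Z 0.25 M; G 61 mM (held); time 3.0 min

- at the start none of E is dissolved
- run time (flask): 3.0 min

1. Z.E at 3.0 min, in percent of the Z charged
2. the change that raises the amount of Z.E at 3.0 min, in percent of the Z charged most ("none" if none brings more than 2 percentage points) (gamma / eta / none)
3. amount of Z.E at 3.0 min, in percent of the Z charged, after eta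

- gamma: doubling the transfer coefficient of step 1, all else as stated
- eta: doubling the saturation concentration of G, all else as stated

Z is the limiting reagent: the transfer of G could deliver at most 4568 % of the charge by 3.0 min into a solution kept empty, far beyond the charge. Each unit of Z has two exits, capture by E or loss to J. After about 0.806 s, a moment I skip, E stands where transfer matches capture. That is 0.838 of saturation at the full charge of Z, rising to saturation as Z falls.

So capture runs at 0.992 times the loss to J at the start and 1.18 times at the end. The share captured drifts from 49.8 % to 54.2 %, a small rise. As an estimate I take the mean of the two ends as the capture share, the part of the charged Z that E takes rather than J, 52.0 %.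

The ledger: the loss to J alone leaves 0.0580 % of Z by 3.0 min, so the Z column closes. J gets 48.0 %. The captured part relaxes between Z.E and Q with 0.807 % of its gap remaining, so Z.E keeps 55.6 % of it. That enters 28.9 % as Z.E and 23.1 % as Q.

Gamma, doubling the transfer coefficient, lifts the starting level of E to 0.912 of saturation and by my reckoning gains 0.59 percentage points. Eta, doubling the saturation concentration, doubles both end ratios and by my reckoning gives 38.0 %, so I choose eta.

The forecast says 28.2 %, eta and 37 %, with Z “split roughly evenly between Z.E and J”; my 28.9 % and 38.0 % stand higher , with the same choice.

The flask gives 28.2 %, eta with a gain of 8.9 points against 1 point for gamma, and 37.0 %.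

At 0.0918 min in this flask, capture uses Z at 1.0 times the rate of the loss to J, and at 3.00 min Z.E and Q together hold 50.2 %, less than my capture share of 52.0 %. With the capture constant doubled instead, the same mean gives 66.7 %, hence 37.1 % as Z.E, and that flask holds 36.1 %.

The numbers are those of an exercise, and the outcome is calculated.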